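## Plan

- **Cuts:** Take off the two acetates. Put back three reductively removable helpers: O‑benzyl on the syringyl phenol and two PhS groups on C7'. Fold the C9–C8–C8'–C9' diol into a five‑membered 5‑menthyloxybutanolide. Then cut C7–C8 (veratryl CH2 to CH) and C7'–C8' in one three‑component disconnection.
- **Enabling feature:** C8 and C8' are adjacent CH centres, each with one CH2O arm and one benzyl arm, so the acyclic core is a ring‑opened, pseudo‑C2‑symmetric γ‑butyrolactone. Closed as ring O1–C2(=C9)–C3(=C8)–C4(=C8')–C5(=C9'), C8' becomes a Michael acceptor carbon and C8 the enolate carbon that results.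
- **Forward order:** No ring of the target is built, since both arenes are bought. C7'–C8' forms by conjugate addition and C7–C8 by enolate benzylation in the same flask. The template ring is then opened reductively, the diol acetylated, and all helpers removed in one hydrogenolysis.
- **Stereochemistry:** l‑Menthol fixes the crystalline (5R) acetal centre of the butenolide. That centre sets C8' (addition anti to O‑menthyl), and C8' sets C8 (alkylation anti to the C8' substituent). The trans ring relation maps onto (8R,8'R), and the auxiliary centre is erased in the reduction.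

Key step: step 5

Assumption: 5‑hydroxyfuran‑2(5H)‑one is taken as purchasable; otherwise it is one step from furfural by dye‑sensitised photo‑oxygenation. Lignan numbering is used: C7/C8/C9 for the 3,4‑dimethoxyphenyl half and C7'/C8'/C9' for the syringyl half.

## Route

Step 1
Reactants: 1 syringaldehyde (4‑hydroxy‑3,5‑dimethoxybenzaldehyde)
Product: 2 4‑(benzyloxy)‑3,5‑dimethoxybenzaldehyde
Conditions: BnBr, K2CO3, DMF, 60 °C
Reagents that add atoms: benzyl bromide, BrCc1ccccc1
Why: Williamson etherification of the acidic phenol masks it with a group that tolerates n‑BuLi, LiAlH4 and Ac2O and can be removed later under neutral reductive conditions.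

Step 2
Reactants: 2 4‑(benzyloxy)‑3,5‑dimethoxybenzaldehyde
Product: 3 2‑(benzyloxy)‑5‑[bis(phenylthio)methyl]‑1,3‑dimethoxybenzene
Conditions: PhSH (2.1 equiv), BF3·OEt2 (cat.), CH2Cl2, 0 °C
Reagents that add atoms: thiophenol, Sc1ccccc1
Why: Lewis‑acid‑catalysed dithioacetalisation of an electron‑rich aryl aldehyde gives the umpolung form of the syringyl benzyl carbon, and catalytic acid at 0 °C should leave the benzyl ether intact.

Step 3
Reactants: 4 3,4‑dimethoxybenzyl alcohol
Product: 5 3,4‑dimethoxybenzyl bromide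
Conditions: PBr3 (0.4 equiv), Et2O, 0 °C; used at once
Reagents that add atoms: phosphorus tribromide, BrP(Br)Br
Why: Bromination of a primary benzylic alcohol through its phosphite ester gives the reactive electron‑rich bromide, which is made fresh because it does not store well.

Step 4
Reactants: 6 5‑hydroxyfuran‑2(5H)‑one; 7 l‑menthol, (1R,2S,5R)
Product: 8 (5R)‑5‑[(1R,2S,5R)‑menthyloxy]furan‑2(5H)‑one
Conditions: CSA (cat.), toluene, Dean–Stark reflux; crystallisation from petroleum ether, mother liquor re‑equilibrated with acid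
Reagents that add atoms: none
Why: Acid‑catalysed acetalisation of the cyclic pseudo‑acid gives both C5 epimers, which interconvert through the ring oxocarbenium ion, and the less soluble (5R) epimer is collected by crystallisation, so the acetal centre is set by crystallisation‑driven epimer selection.

Step 5
Reactants: 3 2‑(benzyloxy)‑5‑[bis(phenylthio)methyl]‑1,3‑dimethoxybenzene; 8 (5R)‑5‑(menthyloxy)furan‑2(5H)‑one; 5 3,4‑dimethoxybenzyl bromide
Product: 11 (3R,4R,5R)‑4‑{[4‑(benzyloxy)‑3,5‑dimethoxyphenyl]bis(phenylthio)methyl}‑3‑(3,4‑dimethoxybenzyl)‑5‑[(1R,2S,5R)‑menthyloxy]dihydrofuran‑2(3H)‑one, via [4‑(benzyloxy)‑3,5‑dimethoxyphenyl]bis(phenylthio)methyllithium 9 (not isolated), via lithium enolate of the (4R,5R) conjugate adduct 10 (not isolated)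
Conditions: 3, n‑BuLi (1.0 equiv), THF, −78 °C; then 8, −78 °C; then 5, DMPU, −78 → −30 °C; aq NH4Cl
Reagents that add atoms: none
Why: Lithiation of 3 gives the soft, doubly sulfur‑stabilised benzylic anion 9, which adds 1,4 to butenolide 8, and the resulting lactone enolate 10 is benzylated in the same flask at ring C3 (= C8) by 5 in an SN2 step; this is the tandem conjugate addition–enolate alkylation (three‑component coupling) of butenolides that is well established for dibenzylbutyrolactone lignans. No ring is closed, and the five‑membered acetal‑lactone ring of 8 serves only as a temporary template. C8' (ring C4) is set by attack of 9 on the face anti to the C5 menthyloxy group, so the auxiliary acetal centre is the only source of absolute configuration. C8 (ring C3) is set by approach of 5 anti to the very large aryl‑bis(phenylthio)methyl group on C4, which should give the 3,4‑trans product. The step needs 1,4‑ over 1,2‑addition (secured by the delocalised, hindered bis(phenylthio) carbanion), C‑mono‑alkylation (secured by the soft benzylic bromide and the crowded tertiary C3–H of 11), and alkylation faster than retro‑Michael cleavage (secured by the electron‑rich bromide and DMPU at low temperature).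

Step 6
Reactants: 11 the (3R,4R,5R) three‑component adduct
Product: 12 (2R,3R)‑2‑{[4‑(benzyloxy)‑3,5‑dimethoxyphenyl]bis(phenylthio)methyl}‑3‑(3,4‑dimethoxybenzyl)butane‑1,4‑diol
Conditions: LiAlH4, THF, 0 °C → rt; H2O/aq NaOH work‑up
Reagents that add atoms: none
Why: LiAlH4 reduction of a γ‑alkoxybutanolide takes the lactone carbonyl (C9) to CH2OH and, after ring opening and loss of menthoxide from the hemiacetal, the acetal carbon (C9') to CH2OH as well, while the thioacetal and ethers are inert and C8/C8' are not touched.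

Step 7
Reactants: 12 the (2R,3R) diol
Product: 13 (2R,3R)‑2‑{[4‑(benzyloxy)‑3,5‑dimethoxyphenyl]bis(phenylthio)methyl}‑3‑(3,4‑dimethoxybenzyl)butane‑1,4‑diyl diacetate
Conditions: Ac2O, pyridine, DMAP (cat.), CH2Cl2, 0 °C → rt
Reagents that add atoms: acetic anhydride, CC(=O)OC(C)=O
Why: DMAP‑catalysed acetylation of two primary alcohols is routine, and because the phenol is still a benzyl ether only the two required esters can form.

Step 8
Reactants: 13 the (2R,3R) diacetate
Product: 14 Justin C, (2R,3R)‑2‑(3,4‑dimethoxybenzyl)‑3‑(4‑hydroxy‑3,5‑dimethoxybenzyl)butane‑1,4‑diyl diacetate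
Conditions: Raney Ni (W‑2, washed neutral, large excess in two portions), H2 (1 atm), EtOH, 50 °C → reflux
Reagents that add atoms: none
Why: Raney nickel hydrogenolysis (Mozingo‑type desulfurisation, known to spare acetates in acetylated sugar dithioacetals) should cleave both benzylic C–S bonds and the aryl benzyl ether in one operation, turning C7' into CH2 and freeing the phenol without touching either stereocentre.

## Compound list

1 | syringaldehyde | COc1cc(C=O)cc(OC)c1O | starting material
2 | 4‑(benzyloxy)‑3,5‑dimethoxybenzaldehyde | COc1cc(C=O)cc(OC)c1OCc1ccccc1 | intermediate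
3 | 2‑(benzyloxy)‑5‑[bis(phenylthio)methyl]‑1,3‑dimethoxybenzene | COc1cc(C(Sc2ccccc2)Sc2ccccc2)cc(OC)c1OCc1ccccc1 | intermediate
4 | 3,4‑dimethoxybenzyl alcohol | COc1ccc(CO)cc1OC | starting material
5 | 3,4‑dimethoxybenzyl bromide | COc1ccc(CBr)cc1OC | intermediate
6 | 5‑hydroxyfuran‑2(5H)‑one (configurationally labile hemiacetal) | O=C1C=CC(O)O1 | starting material
7 | l‑menthol, (1R,2S,5R) | O[C@@H]1C[C@H](C)CC[C@H]1C(C)C | starting material
8 | (5R)‑5‑[(1R,2S,5R)‑menthyloxy]furan‑2(5H)‑one | O=C1C=C[C@H](O[C@@H]2C[C@H](C)CC[C@H]2C(C)C)O1 | intermediate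
9 | [4‑(benzyloxy)‑3,5‑dimethoxyphenyl]bis(phenylthio)methyllithium | [Li]C(Sc1ccccc1)(Sc1ccccc1)c1cc(OC)c(OCc2ccccc2)c(OC)c1 | intermediate
10 | lithium enolate of the (4R,5R) conjugate adduct | [Li]OC1=C[C@@H](C(Sc2ccccc2)(Sc2ccccc2)c2cc(OC)c(OCc3ccccc3)c(OC)c2)[C@H](O[C@@H]2C[C@H](C)CC[C@H]2C(C)C)O1 | intermediate
11 | (3R,4R,5R) three‑component adduct (3,4‑trans, 4,5‑trans lactone acetal) | O=C1O[C@@H](O[C@@H]2C[C@H](C)CC[C@H]2C(C)C)[C@H](C(Sc2ccccc2)(Sc2ccccc2)c2cc(OC)c(OCc3ccccc3)c(OC)c2)[C@H]1Cc1ccc(OC)c(OC)c1 | intermediate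
12 | (2R,3R) diol bearing the C7' bis(phenylthio) group and O‑benzyl | COc1ccc(C[C@@H](CO)[C@H](CO)C(Sc2ccccc2)(Sc2ccccc2)c2cc(OC)c(OCc3ccccc3)c(OC)c2)cc1OC | intermediate
13 | (2R,3R) diacetate bearing the C7' bis(phenylthio) group and O‑benzyl | COc1ccc(C[C@@H](COC(C)=O)[C@H](COC(C)=O)C(Sc2ccccc2)(Sc2ccccc2)c2cc(OC)c(OCc3ccccc3)c(OC)c2)cc1OC | intermediate
14 | Justin C | COc1ccc(C[C@@H](COC(C)=O)[C@H](COC(C)=O)Cc2cc(OC)c(O)c(OC)c2)cc1OC | target

## Step count and risks

Total steps: 8. Longest linear sequence: 6 (steps 1, 2, 5, 6, 7, 8).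

**Step 5.**
- Risk: benzylation of the crowded enolate may be slow, so that retro‑Michael cleavage and proton exchange compete with C–C bond formation.
- Fallback: it sets out from 10 (generated from 3 and 8 as above) and comes back at 14.
- The enolate is protonated at −78 °C (aq NH4Cl) to give the (4R,5R) Michael adduct lactone F1.
- Radical desulfurisation (Bu3SnH, AIBN, toluene, reflux) removes both phenylthio groups with the benzyl ether retained, giving the (4R,5R) β‑benzyl lactone acetal F2.
- The enolate of F2 (LDA, THF, −78 °C) is slim and cannot fragment. It is alkylated with 5 anti to the C4 benzyl group to give the (3R,4R,5R) dibenzyl lactone acetal F3.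
- LiAlH4 gives the (2R,3R) O‑benzyl diol F4, and Ac2O/pyridine gives the (2R,3R) O‑benzyl diacetate F5.
- Hydrogenolysis (H2, Pd/C, EtOAc), now free of sulfur, gives 14.

**Step 8.**
- Risk: sulfur loading of the nickel surface may stop the O‑debenzylation short, and residual alkali on the nickel may cause ethanolysis of the acetates.
- Fallback: it sets out from 12 and comes back at 14.
- The reductive unmasking is moved ahead of the esterification. Diol 12 has nothing base‑labile, so it can be treated exhaustively with Raney Ni/H2 in refluxing EtOH to give the (2R,3R) phenolic diol F6.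
- The two primary alcohols of F6 are then acetylated chemoselectively by a lipase (serine hydrolase class, e.g. immobilised Candida antarctica lipase B) with vinyl acetate in MTBE at 40 °C. Acylation of this type is known to leave phenolic OH groups untouched.

**Step 6.**
- Risk: the hindered aluminium hemiacetal may fail to collapse, so that reduction stalls at the lactol level and the auxiliary is released only on work‑up.
- Fallback: it sets out from 11 and comes back at 12.
- The auxiliary is removed first by reductive hydrolysis (NaBH4, aq KOH, THF/MeOH, then acidification and lactonisation). This gives the plain (3R,4R) trans‑butyrolactone F7, an ordinary γ‑lactone that LiAlH4 should reduce to 12 with no acetal involved.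

## Further compounds

F1 | step 5 | (4R,5R)‑4‑{[4‑(benzyloxy)‑3,5‑dimethoxyphenyl]bis(phenylthio)methyl}‑5‑(menthyloxy)dihydrofuran‑2(3H)‑one | O=C1C[C@@H](C(Sc2ccccc2)(Sc2ccccc2)c2cc(OC)c(OCc3ccccc3)c(OC)c2)[C@H](O[C@@H]2C[C@H](C)CC[C@H]2C(C)C)O1
F2 | step 5 | (4R,5R)‑4‑[4‑(benzyloxy)‑3,5‑dimethoxybenzyl]‑5‑(menthyloxy)dihydrofuran‑2(3H)‑one | O=C1C[C@@H](Cc2cc(OC)c(OCc3ccccc3)c(OC)c2)[C@H](O[C@@H]2C[C@H](C)CC[C@H]2C(C)C)O1
F3 | step 5 | (3R,4R,5R)‑4‑[4‑(benzyloxy)‑3,5‑dimethoxybenzyl]‑3‑(3,4‑dimethoxybenzyl)‑5‑(menthyloxy)dihydrofuran‑2(3H)‑one | O=C1O[C@@H](O[C@@H]2C[C@H](C)CC[C@H]2C(C)C)[C@H](Cc2cc(OC)c(OCc3ccccc3)c(OC)c2)[C@H]1Cc1ccc(OC)c(OC)c1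
F4 | step 5 | (2R,3R)‑2‑[4‑(benzyloxy)‑3,5‑dimethoxybenzyl]‑3‑(3,4‑dimethoxybenzyl)butane‑1,4‑diol | COc1ccc(C[C@@H](CO)[C@H](CO)Cc2cc(OC)c(OCc3ccccc3)c(OC)c2)cc1OC
F5 | step 5 | (2R,3R)‑2‑[4‑(benzyloxy)‑3,5‑dimethoxybenzyl]‑3‑(3,4‑dimethoxybenzyl)butane‑1,4‑diyl diacetate | COc1ccc(C[C@@H](COC(C)=O)[C@H](COC(C)=O)Cc2cc(OC)c(OCc3ccccc3)c(OC)c2)cc1OC
F6 | step 8 | (2R,3R)‑2‑(3,4‑dimethoxybenzyl)‑3‑(4‑hydroxy‑3,5‑dimethoxybenzyl)butane‑1,4‑diol | COc1ccc(C[C@@H](CO)[C@H](CO)Cc2cc(OC)c(O)c(OC)c2)cc1OC
F7 | step 6 | (3R,4R)‑4‑{[4‑(benzyloxy)‑3,5‑dimethoxyphenyl]bis(phenylthio)methyl}‑3‑(3,4‑dimethoxybenzyl)dihydrofuran‑2(3H)‑one | O=C1OC[C@H](C(Sc2ccccc2)(Sc2ccccc2)c2cc(OC)c(OCc3ccccc3)c(OC)c2)[C@H]1Cc1ccc(OC)c(OC)c1
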